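Labdane numbering is used. Ring B is cut at C6–C7 and C8–C9, leaving ring A with C6 on C5 and C9 on C10 and a two-carbon C7–C8 unit. The key step is a radical [4+2] annulation: a primary C6 radical adds to phenyl vinyl sulfone and the new C8 radical closes ring B 6-exo onto the C9=C11 alkene. It exploits the 1,4 relation of C6 and C9 across the C5–C10 bond and the sp2 character of C8, later a ketone and then the exocyclic methylene. The precursor is a 2-(phenylselanylmethyl)cyclohexanone whose quaternary C10 carries the (R)-linalool-derived alkenyl chain.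

Key step: step 6

Remark: commercial (R)-(−)-linalool of high enantiomeric purity is assumed as the source of C13, and the ligand enantiomer in step 4 is the one that gives the C10 configuration drawn.

Step 1
Reactants: 1 (R)-(−)-linalool
Product: 2 (3R)-3-(tert-butyldimethylsilyloxy)-3,7-dimethylocta-1,6-diene
Conditions: tBuMe2SiOTf, 2,6-lutidine, CH2Cl2, 0 °C
Reagents that add atoms: tert-butyldimethylsilyl trifluoromethanesulfonate, CC(C)(C)[Si](C)(C)OS(=O)(=O)C(F)(F)F
Why: Silylation of the hindered tertiary allylic alcohol with a silyl triflate and a non-nucleophilic base is standard and leaves the chiral-pool C13 stereocentre untouched.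

Step 2
Reactants: 2 (3R)-3-(tert-butyldimethylsilyloxy)-3,7-dimethylocta-1,6-diene
Product: 3 (4R)-4-(tert-butyldimethylsilyloxy)-4-methylhex-5-enal
Conditions: O3 (1 equiv, dye end-point), CH2Cl2–MeOH, −78 °C; then PPh3
Reagents that add atoms: ozone, [O-][O+]=O
Why: Ozonolysis with reductive work-up should cleave the electron-rich trisubstituted alkene much faster than the monosubstituted vinyl group, releasing C9 as the aldehyde carbon.

Step 3
Reactants: 3 (4R)-4-(tert-butyldimethylsilyloxy)-4-methylhex-5-enal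
Product: 5 (3R)-3-(tert-butyldimethylsilyloxy)-3-methylhex-1-en-5-yne, via alkenyl nonaflate 4 (not isolated)
Conditions: C4F9SO2F, tBuN=P(NC4H8)3 (phosphazene base), DMF, −20 °C to rt
Reagents that add atoms: none
Why: One-pot nonaflation of the aldehyde enolate and base-induced elimination of the alkenyl nonaflate converts the aldehyde into the terminal alkyne with the same carbon count (its carbons become C9 and C11), and the hindered tertiary silyl ether should outlast the fluoride formed at low temperature.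

Step 4
Reactants: 5 (3R)-3-(tert-butyldimethylsilyloxy)-3-methylhex-1-en-5-yne, 6 3-methylcyclohex-2-en-1-one
Product: 9 tert-butyl({(3R,5E)-3-methyl-6-[(1R)-1-methyl-3-(trimethylsilyloxy)cyclohex-2-en-1-yl]hexa-1,5-dien-3-yl}oxy)dimethylsilane, via alkenylalane 7 (not isolated), via aluminium enolate 8 (not isolated)
Conditions: iBu2AlH, hexane, 50 °C; then 6, CuO2CC4H3S (monovalent copper thiophene-2-carboxylate, 10 mol %), chiral phosphinamine ligand Ph2P–N[CH(CH3)(2-naphthyl)]2 (11 mol %), Et2O, −30 °C; then Me3SiOTf, Et3N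
Reagents that add atoms: trimethylsilyl trifluoromethanesulfonate, C[Si](C)(C)OS(=O)(=O)C(F)(F)F
Why: syn-Hydroalumination gives the (E)-alkenylalane, and copper-catalysed asymmetric conjugate addition of alkenylalanes to 3-substituted cyclohexenones builds the quaternary C10 with the face fixed by the chiral ligand (the remote C13 centre should not interfere), the enolate being trapped regiospecifically as the C4–C5 silyl enol ether.

Step 5
Reactants: 9 tert-butyl({(3R,5E)-3-methyl-6-[(1R)-1-methyl-3-(trimethylsilyloxy)cyclohex-2-en-1-yl]hexa-1,5-dien-3-yl}oxy)dimethylsilane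
Product: 13 (3R)-3-[(1E,4R)-4-(tert-butyldimethylsilyloxy)-4-methylhexa-1,5-dien-1-yl]-3-methyl-2-[(phenylselanyl)methyl]cyclohexan-1-one (C2 epimers; ring C2 is C5 and ring C3 is C10), via Mannich base 10 (not isolated), via ammonium iodide 11 (not isolated), via methylene ketone 12 (not isolated)
Conditions: CH2=NMe2 I (Eschenmoser's salt), CH2Cl2, rt; MeI; evaporate; PhSeH, Et3N, THF, 0 °C to rt
Reagents that add atoms: N,N-dimethylmethyleneiminium iodide, C=[N+](C)C.[I-]; benzeneselenol, [SeH]c1ccccc1
Why: Mannich aminomethylation of the silyl enol ether at C5, quaternisation and elimination to the α-methylene ketone, then conjugate addition of the selenol (selena-Michael addition) install C6 with a radical leaving group, C5 forming as a mixture that is corrected in step 6.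

Step 6
Reactants: 13 (3R)-3-[(1E,4R)-4-(tert-butyldimethylsilyloxy)-4-methylhexa-1,5-dien-1-yl]-3-methyl-2-[(phenylselanyl)methyl]cyclohexan-1-one, 14 phenyl vinyl sulfone
Product: 16 (13R)-13-(tert-butyldimethylsilyloxy)-8-(phenylsulfonyl)-17,18,19-trinorlabd-14-en-4-one (5α-H and 10β-CH3 trans-fused; C8/C9 epimers), via unequilibrated decalone sulfone 15 (not isolated)
Conditions: 14 (1.2 equiv), Bu3SnH (syringe pump), AIBN, PhH (0.01 M), 80 °C; then K2CO3, MeOH, rt
Reagents that add atoms: none
Why: The tributyltin radical abstracts PhSe from 13 to give the primary C6 radical, which adds to the CH2 terminus of 14 (bond C6–C7); the electrophilic α-sulfonyl radical at C8 then attacks C9 of the (E)-alkene (bond C8–C9) and the C11 radical is reduced by Bu3SnH. This is a tin hydride radical annulation (Giese addition followed by exo cyclisation), the six-ring counterpart of the [3+2] radical annulations known with vinyl sulfones. Ring B closes in the 6-exo-trig mode through a chair-like transition state templated by ring A, and no 1,5-hydrogen shift is open to the C8 radical because C4 and C10 carry no hydrogen. C8 and C9 form as mixtures (the chair with C11 equatorial should lead) and need no control here, since C8 becomes a ketone in step 10, where C9 is equilibrated; C5 is set by the K2CO3 epimerisation next to the C4 ketone, which should favour the trans-fused decalone. The step needs chemoselectivity (the C6 radical must add to 14 before it is reduced, the C8 radical must cyclise before it is reduced, and the C11 radical must be reduced before it adds to a second sulfone) and 6-exo over 7-endo closure; slow addition of Bu3SnH, near-stoichiometric 14, high dilution and the gem-disubstituted C10 in the tether work in this direction.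

Step 7
Reactants: 16 (13R)-13-(tert-butyldimethylsilyloxy)-8-(phenylsulfonyl)-17,18,19-trinorlabd-14-en-4-one
Product: 18 (13R)-13-(tert-butyldimethylsilyloxy)-8-(phenylsulfonyl)-17,18-dinorlabd-14-en-19-al (C4/C8/C9 epimers), via enol ether 17 (not isolated)
Conditions: Ph3P(CH2OMe)Cl, KN(SiMe3)2, THF, 0 °C to rt; then aq. (CO2H)2, THF
Reagents that add atoms: (methoxymethylene)triphenylphosphorane, COC=P(c1ccccc1)(c1ccccc1)c1ccccc1; water, O
Why: Wittig methoxymethylenation of the C4 ketone and hydrolysis of the enol ether is the classical one-carbon homologation to the aldehyde (C19), the C4 configuration being irrelevant because it is planarised in step 8 and the sulfone being inert to the ylide.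

Step 8
Reactants: 18 (13R)-13-(tert-butyldimethylsilyloxy)-8-(phenylsulfonyl)-17,18-dinorlabd-14-en-19-al
Product: 19 (13R)-13-(tert-butyldimethylsilyloxy)-8-(phenylsulfonyl)-17-norlabd-14-en-19-al (4α-CH3 and 4β-CHO; C8/C9 epimers)
Conditions: KOtBu, MeI, THF–tBuOH, 0 °C
Reagents that add atoms: iodomethane, CI
Why: Enolate C-methylation of the α-branched aldehyde (whose α-hydrogen is far more acidic than the one next to the sulfone) should take MeI on the α face, away from the 1,3-related axial C10 methyl group, giving the 4α-methyl-4β-formyl arrangement as in related 10-methyl-trans-decalins.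

Step 9
Reactants: 19 (13R)-13-(tert-butyldimethylsilyloxy)-8-(phenylsulfonyl)-17-norlabd-14-en-19-al
Product: 20 (13R)-13-(tert-butyldimethylsilyloxy)-8-(phenylsulfonyl)-17-norlabd-14-en-19-ol (C8/C9 epimers)
Conditions: NaBH4, MeOH, 0 °C
Reagents that add atoms: none
Why: Chemoselective hydride reduction of the neopentyl aldehyde gives the C19 alcohol without touching the sulfone or the alkenes.

Step 10
Reactants: 20 (13R)-13-(tert-butyldimethylsilyloxy)-8-(phenylsulfonyl)-17-norlabd-14-en-19-ol
Product: 22 (13R)-13-(tert-butyldimethylsilyloxy)-19-hydroxy-17-norlabd-14-en-8-one (9α-H), via ketone epimer mixture 21 (not isolated)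
Conditions: LiN(iPr)2 (2.5 equiv), THF, −78 °C; Me3SiOOSiMe3; then NaOMe, MeOH, rt
Reagents that add atoms: bis(trimethylsilyl) peroxide, C[Si](C)(C)OO[Si](C)(C)C
Why: Oxidative desulfonylation (the α-sulfonyl carbanion is oxygenated by the silyl peroxide and the α-silyloxy sulfone collapses to the ketone with loss of sulfinate) unveils the C8 ketone, and base equilibration through its enolate should then place the C9 side chain equatorial (9α-H), the thermodynamically preferred epimer.

Step 11
Reactants: 22 (13R)-13-(tert-butyldimethylsilyloxy)-19-hydroxy-17-norlabd-14-en-8-one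
Product: 23 (13R)-13-(tert-butyldimethylsilyloxy)labda-8(17),14-dien-19-ol
Conditions: Ph3PCH3Br, KOtBu (excess), toluene, 80 °C
Reagents that add atoms: methylenetriphenylphosphorane, C=P(c1ccccc1)(c1ccccc1)c1ccccc1
Why: Wittig methylenation of the 8-ketone installs C17, excess ylide tolerating the free alcohol and C9 staying at its thermodynamic configuration under the basic conditions.

Step 12
Reactants: 23 (13R)-13-(tert-butyldimethylsilyloxy)labda-8(17),14-dien-19-ol
Product: 24 (13R)-labda-8(17),14-diene-13,19-diol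
Conditions: Bu4NF, THF, 50 °C
Reagents that add atoms: none
Why: Fluoride-mediated desilylation frees the tertiary C13 alcohol without affecting any stereocentre.

Step 13
Reactants: 24 (13R)-labda-8(17),14-diene-13,19-diol, 25 tigloyl chloride
Product: 26 (13R)-13-hydroxylabda-8(17),14-dien-19-yl (2E)-2-methylbut-2-enoate (CNP0313179.1)
Conditions: 25 (1.2 equiv), pyridine, DMAP (cat.), CH2Cl2, 0 °C to rt
Reagents that add atoms: none
Why: DMAP-catalysed acylation with the acid chloride should be selective for the primary C19 alcohol over the tertiary allylic C13 alcohol and retains the (E) geometry of the tiglate.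

Compound list
1 | (R)-(−)-linalool, (3R)-3,7-dimethylocta-1,6-dien-3-ol | C=C[C@](C)(O)CCC=C(C)C | starting material
2 | (3R)-3-(tert-butyldimethylsilyloxy)-3,7-dimethylocta-1,6-diene | C=C[C@](C)(O[Si](C)(C)C(C)(C)C)CCC=C(C)C | intermediate
3 | (4R)-4-(tert-butyldimethylsilyloxy)-4-methylhex-5-enal | C=C[C@](C)(O[Si](C)(C)C(C)(C)C)CCC=O | intermediate
4 | (4R)-4-(tert-butyldimethylsilyloxy)-4-methylhexa-1,5-dien-1-yl nonafluorobutanesulfonate (E/Z mixture) | C=C[C@](C)(O[Si](C)(C)C(C)(C)C)CC=COS(=O)(=O)C(F)(F)C(F)(F)C(F)(F)C(F)(F)F | intermediate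
5 | (3R)-3-(tert-butyldimethylsilyloxy)-3-methylhex-1-en-5-yne | C=C[C@](C)(O[Si](C)(C)C(C)(C)C)CC#C | intermediate
6 | 3-methylcyclohex-2-en-1-one | CC1=CC(=O)CCC1 | starting material
7 | diisobutyl[(1E,4R)-4-(tert-butyldimethylsilyloxy)-4-methylhexa-1,5-dien-1-yl]alumane | C=C[C@](C)(O[Si](C)(C)C(C)(C)C)C/C=C/[Al](CC(C)C)CC(C)C | intermediate
8 | diisobutylaluminium enolate corresponding to 9 | C=C[C@](C)(O[Si](C)(C)C(C)(C)C)C/C=C/[C@]1(C)C=C(O[Al](CC(C)C)CC(C)C)CCC1 | intermediate
9 | tert-butyl({(3R,5E)-3-methyl-6-[(1R)-1-methyl-3-(trimethylsilyloxy)cyclohex-2-en-1-yl]hexa-1,5-dien-3-yl}oxy)dimethylsilane | C=C[C@](C)(O[Si](C)(C)C(C)(C)C)C/C=C/[C@]1(C)C=C(O[Si](C)(C)C)CCC1 | intermediate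
10 | (3R)-3-[(1E,4R)-4-(tert-butyldimethylsilyloxy)-4-methylhexa-1,5-dien-1-yl]-2-[(dimethylamino)methyl]-3-methylcyclohexan-1-one (C2 epimers) | C=C[C@](C)(O[Si](C)(C)C(C)(C)C)C/C=C/[C@]1(C)C(CN(C)C)C(=O)CCC1 | intermediate
11 | trimethylammonium iodide of 10 | C=C[C@](C)(O[Si](C)(C)C(C)(C)C)C/C=C/[C@]1(C)C(C[N+](C)(C)C)C(=O)CCC1.[I-] | intermediate
12 | (3R)-3-[(1E,4R)-4-(tert-butyldimethylsilyloxy)-4-methylhexa-1,5-dien-1-yl]-3-methyl-2-methylidenecyclohexan-1-one | C=C[C@](C)(O[Si](C)(C)C(C)(C)C)C/C=C/[C@]1(C)C(=C)C(=O)CCC1 | intermediate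
13 | (3R)-3-[(1E,4R)-4-(tert-butyldimethylsilyloxy)-4-methylhexa-1,5-dien-1-yl]-3-methyl-2-[(phenylselanyl)methyl]cyclohexan-1-one (C2 epimers) | C=C[C@](C)(O[Si](C)(C)C(C)(C)C)C/C=C/[C@]1(C)C(C[Se]c2ccccc2)C(=O)CCC1 | intermediate
14 | phenyl vinyl sulfone | C=CS(=O)(=O)c1ccccc1 | starting material
15 | (13R)-13-(tert-butyldimethylsilyloxy)-8-(phenylsulfonyl)-17,18,19-trinorlabd-14-en-4-one as a C5/C8/C9 epimer mixture | C=C[C@](C)(O[Si](C)(C)C(C)(C)C)CCC1C(S(=O)(=O)c3ccccc3)CCC2C(=O)CCC[C@]12C | intermediate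
16 | (13R)-13-(tert-butyldimethylsilyloxy)-8-(phenylsulfonyl)-17,18,19-trinorlabd-14-en-4-one, 5α-H and 10β-CH3 (trans-fused), C8/C9 epimers | C=C[C@](C)(O[Si](C)(C)C(C)(C)C)CCC1C(S(=O)(=O)c3ccccc3)CC[C@H]2C(=O)CCC[C@]12C | intermediate
17 | (13R)-13-(tert-butyldimethylsilyloxy)-19-methoxy-8-(phenylsulfonyl)-17,18-dinorlabda-4(19),14-diene | C=C[C@](C)(O[Si](C)(C)C(C)(C)C)CCC1C(S(=O)(=O)c3ccccc3)CC[C@H]2C(=COC)CCC[C@]12C | intermediate
18 | (13R)-13-(tert-butyldimethylsilyloxy)-8-(phenylsulfonyl)-17,18-dinorlabd-14-en-19-al (C4/C8/C9 epimers) | C=C[C@](C)(O[Si](C)(C)C(C)(C)C)CCC1C(S(=O)(=O)c3ccccc3)CC[C@H]2C(C=O)CCC[C@]12C | intermediate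
19 | (13R)-13-(tert-butyldimethylsilyloxy)-8-(phenylsulfonyl)-17-norlabd-14-en-19-al, 4α-CH3 and 4β-CHO (C8/C9 epimers) | C=C[C@](C)(O[Si](C)(C)C(C)(C)C)CCC1C(S(=O)(=O)c3ccccc3)CC[C@H]2[C@@](C)(C=O)CCC[C@]12C | intermediate
20 | (13R)-13-(tert-butyldimethylsilyloxy)-8-(phenylsulfonyl)-17-norlabd-14-en-19-ol (C8/C9 epimers) | C=C[C@](C)(O[Si](C)(C)C(C)(C)C)CCC1C(S(=O)(=O)c3ccccc3)CC[C@H]2[C@@](C)(CO)CCC[C@]12C | intermediate
21 | (13R)-13-(tert-butyldimethylsilyloxy)-19-hydroxy-17-norlabd-14-en-8-one as a C9 epimer mixture | C=C[C@](C)(O[Si](C)(C)C(C)(C)C)CCC1C(=O)CC[C@H]2[C@@](C)(CO)CCC[C@]12C | intermediate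
22 | (13R)-13-(tert-butyldimethylsilyloxy)-19-hydroxy-17-norlabd-14-en-8-one (9α-H) | C=C[C@](C)(O[Si](C)(C)C(C)(C)C)CC[C@H]1C(=O)CC[C@H]2[C@@](C)(CO)CCC[C@]12C | intermediate
23 | (13R)-13-(tert-butyldimethylsilyloxy)labda-8(17),14-dien-19-ol | C=C[C@](C)(O[Si](C)(C)C(C)(C)C)CC[C@H]1C(=C)CC[C@H]2[C@@](C)(CO)CCC[C@]12C | intermediate
24 | (13R)-labda-8(17),14-diene-13,19-diol | C=C[C@](C)(O)CC[C@H]1C(=C)CC[C@H]2[C@@](C)(CO)CCC[C@]12C | intermediate
25 | tigloyl chloride, (2E)-2-methylbut-2-enoyl chloride | ClC(=O)/C(C)=C/C | starting material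
26 | (4S,5R,9S,10R,13R)-13-hydroxylabda-8(17),14-dien-19-yl (2E)-2-methylbut-2-enoate | C=C[C@](C)(O)CC[C@H]1C(=C)CC[C@H]2[C@@](C)(COC(=O)/C(C)=C/C)CCC[C@]12C | target

Total step count: 13. Longest linear sequence: 13 steps (1 to 26).

Steps most likely to fail:

Step 6. The radical chain may leak: the C8 radical can be reduced before ring closure, and the cyclised C11 radical can be captured by a second molecule of the sulfone. The fallback sets out from 13 and comes back at 23; it makes the two bonds in separate radical steps through a vinyl bromide. Keck allylation of 13 with tributyl(2-bromoallyl)stannane and AIBN should give (3R)-2-(3-bromobut-3-en-1-yl)-3-[(1E,4R)-4-(tert-butyldimethylsilyloxy)-4-methylhexa-1,5-dien-1-yl]-3-methylcyclohexan-1-one F1. Bu3SnH and AIBN at high dilution then close ring B by 6-exo cyclisation of the vinyl radical, and K2CO3 in MeOH equilibrates C5, to give (13R)-13-(tert-butyldimethylsilyloxy)-18,19-dinorlabda-8(17),14-dien-4-one F2; C9 is not equilibrated on this path, so its epimers have to be separated here. Methoxymethylenation and hydrolysis as in step 7 lead to (13R)-13-(tert-butyldimethylsilyloxy)-18-norlabda-8(17),14-dien-19-al F3, methylation as in step 8 to (13R)-13-(tert-butyldimethylsilyloxy)labda-8(17),14-dien-19-al F4, and NaBH4 reduction to 23.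

Step 10. Deprotonation at the hindered C8 beside a lithium alkoxide may be incomplete, or the peroxide may be consumed by the alkoxide, so that the sulfone is returned. The fallback sets out from 20 and comes back at 22; it replaces the peroxide oxidation by sulfenylation and hydrolysis. LiN(iPr)2 followed by PhSSPh should give (13R)-13-(tert-butyldimethylsilyloxy)-8-(phenylsulfanyl)-8-(phenylsulfonyl)-17-norlabd-14-en-19-ol F5, a masked ketone, which is hydrolysed with CuCl2 on wet SiO2 and then equilibrated with NaOMe in MeOH to 22.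

Step 4. Facial selectivity of the alkenyl transfer may be poor, and the alkyne may be deprotonated instead of hydroaluminated. The fallback sets out from 5 and comes back at 9; it reverses the roles of the two groups on C10. Hydrozirconation with Cp2Zr(H)Cl and iodination give (1E,4R)-4-(tert-butyldimethylsilyloxy)-1-iodo-4-methylhexa-1,5-diene F6. Lithium–iodine exchange with tBuLi, addition to 3-ethoxycyclohex-2-en-1-one and acidic work-up (Stork–Danheiser transposition) give 3-[(1E,4R)-4-(tert-butyldimethylsilyloxy)-4-methylhexa-1,5-dien-1-yl]cyclohex-2-en-1-one F7. Copper-catalysed asymmetric 1,4-addition of Me3Al with a chiral phosphoramidite ligand and Me3SiOTf trapping then lead to 9.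

Further compounds
F1 | step 6 | (3R)-2-(3-bromobut-3-en-1-yl)-3-[(1E,4R)-4-(tert-butyldimethylsilyloxy)-4-methylhexa-1,5-dien-1-yl]-3-methylcyclohexan-1-one | C=C[C@](C)(O[Si](C)(C)C(C)(C)C)C/C=C/[C@]1(C)C(CCC(Br)=C)C(=O)CCC1
F2 | step 6 | (13R)-13-(tert-butyldimethylsilyloxy)-18,19-dinorlabda-8(17),14-dien-4-one | C=C[C@](C)(O[Si](C)(C)C(C)(C)C)CC[C@H]1C(=C)CC[C@H]2C(=O)CCC[C@]12C
F3 | step 6 | (13R)-13-(tert-butyldimethylsilyloxy)-18-norlabda-8(17),14-dien-19-al (C4 epimers) | C=C[C@](C)(O[Si](C)(C)C(C)(C)C)CC[C@H]1C(=C)CC[C@H]2C(C=O)CCC[C@]12C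
F4 | step 6 | (13R)-13-(tert-butyldimethylsilyloxy)labda-8(17),14-dien-19-al | C=C[C@](C)(O[Si](C)(C)C(C)(C)C)CC[C@H]1C(=C)CC[C@H]2[C@@](C)(C=O)CCC[C@]12C
F5 | step 10 | (13R)-13-(tert-butyldimethylsilyloxy)-8-(phenylsulfanyl)-8-(phenylsulfonyl)-17-norlabd-14-en-19-ol | C=C[C@](C)(O[Si](C)(C)C(C)(C)C)CCC1C(Sc4ccccc4)(S(=O)(=O)c3ccccc3)CC[C@H]2[C@@](C)(CO)CCC[C@]12C
F6 | step 4 | (1E,4R)-4-(tert-butyldimethylsilyloxy)-1-iodo-4-methylhexa-1,5-diene | C=C[C@](C)(O[Si](C)(C)C(C)(C)C)C/C=C/I
F7 | step 4 | 3-[(1E,4R)-4-(tert-butyldimethylsilyloxy)-4-methylhexa-1,5-dien-1-yl]cyclohex-2-en-1-one | C=C[C@](C)(O[Si](C)(C)C(C)(C)C)C/C=C/C1=CC(=O)CCC1
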